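## The problem

The target 24 is a 1,2-dioxolane-3-acetic acid. Numbering used throughout: C1 carboxyl, C2, ring C3–C4–C5 with O2 on C3 and O1 on C5, chain from C6, methyl-bearing C7, alkenes C10=C11 and C14=C15, phenyl on C15. Both oxygen-bearing ring carbons are fully substituted: C3 carries a methyl group and the CH2CO2H arm, C5 a methyl group and the chain, and only the C4 methylene lies between them. A synthesis must therefore build two quaternary peroxide-bearing centres in a 1,3-relationship with the ring methyl groups trans, (3S,5R), and neither centre has a hydrogen through which it could be corrected later. The third stereocentre, C7 (R), lies outside the ring and one methylene away from C5. It is too remote to direct bond formation at C5 or C3, but it can be bought in the chiral pool and, being fixed, makes all C3/C5 isomers diastereomers that can be separated. The O–O bond rules out hydrogenation, dissolving metals, aluminium hydrides and low-valent metals once the ring exists. The (5E,9E)-styryl diene is a nucleophile toward cations and electrophilic oxidants, and its C10=C11 geometry has to be controlled. The β-peroxy carbonyl unit C1–C3 can open by retro-oxa-Michael loss of the peroxide under base at the aldehyde or ester level. A short solution is possible because C5 with its methyl group, C6 and C4 is a 2-methyl-1-alkene that has taken up a peroxide oxygen at the substituted carbon and a carbon electrophile at its CH2 end, while C3 with its methyl group and two-carbon arm is the carbonyl carbon of a 4-oxygenated butan-2-one, that is, a latent peroxycarbenium ion.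

## Retrosynthesis

**C1 oxidation level.** No skeletal bond is cut. The acid 24 is taken back through the transient aldehyde 23 to the primary alcohol 22, and 22 to its benzoate 21. Keeping C1 as a protected alcohol means the C2 hydrogens are never acidic while strong base is in use, so the base-labile β-peroxy carbonyl unit appears only in the final step. The forward reactions must be a carbonate-level benzoate methanolysis and an alcohol-to-acid oxidation that spares a dialkyl peroxide, an isolated alkene and a styrene.

**C10=C11.** The double bond of 21 is cut to aldehyde 20 and the tetrazolyl sulfone 17. A cut at C12–C13 (allyl–allyl coupling) would raise regiochemical ambiguity, and sp2–sp3 couplings at C9–C10 or C11–C12 would bring low-valent metals next to the peroxide. The chosen cut removes the whole styryl diene, the one part of the chain that cannot be present during a cationic ring formation, and leaves an aldehyde with no stereocentre at its α- or β-carbon. Aldehyde 20 comes from alcohol 19 and this from silyl ether 18. The forward olefination must be E-selective between two unbranched partners and must not touch the benzoate or the peroxide.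

**C3–C4 and O1–C5 (key disconnection).** The ring of 18 is opened at these two bonds to the silylperoxy ketal 11 and the chiral alkene 7.
- Against the mirror-image pair of cuts (C4–C5 and O2–C3): the chosen sense ionises the cheap, racemic three-step fragment 11, which can be used in excess, and keeps the chiral fragment 7 as the limiting nucleophile.
- Against a carboxyl-level arm: a carbonyl at C1 would sit β to the cationic centre and make C2 acidic, so the arm is carried as the benzoate of a primary alcohol.
- Simplification: a ring with two quaternary centres falls to two acyclic pieces, one without any stereocentre of consequence and one with C7 alone.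
- Demands: Markovnikov attack, ring closure faster than proton loss, and survival of the silyl ether and benzoate under the Lewis acid. No facial control is expected, so the isomers have to be separated.

**Alkene 7.** The C4=C5 bond is cut by methylenation to methyl ketone 6. Ketone 6 is taken back to alcohol 5, to diol 4 (primary-selective silylation), through ozonide 3 to the alkenol 2 (cleavage of the isopropylidene end, which becomes C10), and by methyl addition to (R)-citronellal 1. The chiral pool supplies C7 in the correct sense and C6–C10 without any chain extension. The forward steps must leave the C7 centre, which is β to every carbonyl on the way, untouched.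

**Peroxyketal 11.** The O–Si bond is cut to hydroperoxy ketal 10. Ketal 10 is taken back by alkene ozonolysis in an alcohol medium that supplies the methoxy group to the benzoate 9 of the commercial alkenol 8. This is preferred over ketalisation and perhydrolysis of a β-acyloxy ketone, which tends to eliminate to an enone and needs concentrated peroxide. The ozonolysis must fragment toward the substituted carbonyl oxide.

**Sulfone 17.** S-oxidation leads back to sulfide 16 and the C–S bond to alcohol 15. Alcohol 15 comes from ester 14, whose C12–C13 bond is cut to cinnamyl bromide 12 and tert-butyl acetate 13. The E-styrene is bought with 12 and never has to be made.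

## Roads not taken

**Alternative 1:** The ring is cut at both C–O bonds (O1–C5 and O2–C3), with the acetic acid arm added to C3 afterwards. In the forward sense enone A1 forms an iminium ion with a 9-amino-9-deoxy-epi-cinchona primary amine salt. Aqueous H2O2 adds at C5, and the new OOH group closes onto the C3 carbonyl to give dioxolanol A2. A2 would be converted into the methyl peroxyketal A3 and substituted with a silyl ketene acetal under a Lewis acid.
- Merits: it is the only plan in which the absolute configuration at C5 could come from a catalyst instead of a separation. The whole diene chain can be present from the start, because nothing cationic or metallic acts on it.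
- Weak points: the reaction type is established for β-monosubstituted enones. With the β,β-disubstituted A1 the addition must create a fully substituted C–O centre, is slower and more reversible, and the catalyst must distinguish methyl from a CH2 group. The enone geometry can scramble through the dienamine. C3 is still unset after the key step, and the later substitution through a peroxycarbenium ion has no better control than the ring closure of the chosen plan.
- Comparison: if the hydroperoxidation were selective, this road would halve the number of isomers and avoid a late olefination, which is a real advantage. The chosen plan offers instead a key step whose reaction class is known on this exact substitution pattern and which forms the ring and both quaternary centres together.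

**Alternative 2:** The cuts are O2–C3 and C1–C2. The precursor is the tertiary hydroperoxide A4 with a methallyl group. With Pd(OAc)2, benzoquinone and CO in methanol, the hydroperoxide would add to the alkene in a 5-exo closure. The carbon–palladium bond formed at C2 has no β-hydrogen, because C3 is quaternary, and would be carbonylated to give methyl ester A5.
- Merits: C1 arrives at the ester level, so the end game is one saponification. The blocked β-elimination is ideal for CO insertion. The diene could in principle already be present.
- Weak points: A4 must be a single configuration at C5, and no direct stereoselective route to such a tertiary hydroperoxide exists, so the C5 problem is moved and not solved. Hydroperoxides oxidise palladium and are themselves reduced under CO and palladium. Carbonylative capture after peroxypalladation has no precedent, only non-carbonylative cyclisations of unsaturated hydroperoxides. Divalent palladium with benzoquinone can also oxidise the styryl diene.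
- Comparison: after ring formation this road is clearly shorter than the chosen one. The chosen plan offers a key step of known type and needs no configurationally defined tertiary hydroperoxide.

**Alternative 3:** The cuts are C4–C5 and O2–C3, the reverse assignment of roles. The C5 peroxycarbenium ion released by SnCl4 from the silylperoxy ketal A6 (derived from ketone 6) is attacked by methyl 3-methylbut-3-enoate A7. The tertiary C3 cation is then closed by the peroxide oxygen to give ester A8.
- Merits: it uses the same reaction class and the same number of fragments. C1 is delivered as the ester, so benzoate cleavage and the final oxidation are not needed. A7 is commercial.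
- Weak points: A7 is a β,γ-unsaturated ester, so the alkene is inductively deactivated and can isomerise into conjugation under the Lewis acid. The cation formed at C3 lies β to the ester carbonyl and next to acidic C2 hydrogens, so proton loss to a conjugated enoate competes with ring closure. The valuable chiral fragment is the one that is ionised and cannot be used in excess cheaply. The β-peroxy ester must then survive the basic olefination, with a risk of E1cB ring opening. There is no stereocontrol here either.
- Comparison: this road is two steps shorter on paper. The chosen plan spends those steps on an unactivated 2-methyl-1-alkene as the nucleophile, a plain trialkyl cation in the ring closure, the cheap partner as the ionised one, and no enolisable carbonyl beside the peroxide until the last step. The reversed sense is kept in reserve with alkene 9 in place of A7.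

Key step: step 13

Remark: the carbinol centres of 2–5 and the ketal carbon of 10 and 11 are destroyed or planarised later and are carried as mixtures. It is assumed that the four diastereomers of step 13 can be separated by chromatography, with the ring configuration read from NOE contacts and the relation to C7 from a crystalline derivative.

## Route

Step 1
Reactants: 1 (R)-citronellal [(3R)-3,7-dimethyloct-6-enal]
Product: 2 (4R)-4,8-dimethylnon-7-en-2-ol (mixture of C2 epimers)
Conditions: MeMgBr, Et2O, −78 → 0 °C; aq. NH4Cl
Reagents that add atoms: methylmagnesium bromide, C[Mg]Br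
Why: Grignard addition to the aldehyde; the new carbinol centre is formed without control and is removed in step 4, and the methyl-bearing centre is β to the carbonyl and cannot epimerise.

Step 2
Reactants: 2 (4R)-4,8-dimethylnon-7-en-2-ol
Product: 4 (4R)-4-methylheptane-1,6-diol as a mixture of C6 epimers, via ozonide 3 (not isolated)
Conditions: O3, CH2Cl2, −78 °C; then NaBH4, MeOH, −78 °C → rt
Reagents that add atoms: ozone, O=[O+][O-]
Why: Ozonolysis of the trisubstituted alkene followed by borohydride reduction of the ozonide in the same flask gives the primary alcohol; the free secondary alcohol is inert and no stereocentre is touched.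

Step 3
Reactants: 4 (4R)-4-methylheptane-1,6-diol
Product: 5 (4R)-7-{[tert-butyl(diphenyl)silyl]oxy}-4-methylheptan-2-ol (mixture of C2 epimers)
Conditions: tBuPh2SiCl (1.05 equiv), imidazole, CH2Cl2, 0 °C
Reagents that add atoms: tert-butyl(chloro)diphenylsilane, CC(C)(C)[Si](Cl)(c1ccccc1)c1ccccc1
Why: Silyl ether formation; the bulky silyl chloride used near stoichiometry at 0 °C distinguishes the primary from the secondary hydroxyl group.

Step 4
Reactants: 5 (4R)-7-{[tert-butyl(diphenyl)silyl]oxy}-4-methylheptan-2-ol
Product: 6 (4R)-7-{[tert-butyl(diphenyl)silyl]oxy}-4-methylheptan-2-one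
Conditions: Dess–Martin periodinane, CH2Cl2, 0 °C → rt
Reagents that add atoms: none
Why: Dess–Martin oxidation of a secondary alcohol to the methyl ketone under near-neutral conditions that keep the silyl ether; the stereocentre is β to the new carbonyl.

Step 5
Reactants: 6 (4R)-7-{[tert-butyl(diphenyl)silyl]oxy}-4-methylheptan-2-one
Product: 7 tert-butyl{[(4R)-4,6-dimethylhept-6-en-1-yl]oxy}diphenylsilane
Conditions: Ph3PCH3Br, KOtBu, THF, 0 °C → rt
Reagents that add atoms: methyltriphenylphosphonium bromide, C[P+](c1ccccc1)(c1ccccc1)c1ccccc1.[Br-]
Why: Wittig methylenation of a methyl ketone with the non-stabilised ylide; the new CH2 is the future ring carbon C4.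

Step 6
Reactants: 8 3-methylbut-3-en-1-ol
Product: 9 3-methylbut-3-en-1-yl benzoate
Conditions: BzCl, Et3N, 4-(dimethylamino)pyridine (cat.), CH2Cl2, 0 °C → rt
Reagents that add atoms: benzoyl chloride, O=C(Cl)c1ccccc1
Why: Nucleophile-catalysed acylation of a primary alcohol; the benzoate is stable to ozone and Lewis acid and is removable later without reduction.

Step 7
Reactants: 9 3-methylbut-3-en-1-yl benzoate
Product: 10 3-hydroperoxy-3-methoxybutyl benzoate (racemic)
Conditions: O3, CH2Cl2/MeOH, −78 °C; N2 purge; concentration below rt, no reductive work-up
Reagents that add atoms: ozone, O=[O+][O-]; methanol, CO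
Why: Criegee ozonolysis of a 1,1-disubstituted alkene: the primary ozonide fragments to formaldehyde and the more substituted carbonyl oxide, which methanol traps as the α-methoxy hydroperoxide; the new ketal centre is racemic and is planarised in step 13.

Step 8
Reactants: 10 3-hydroperoxy-3-methoxybutyl benzoate
Product: 11 3-methoxy-3-[(triethylsilyl)peroxy]butyl benzoate (racemic)
Conditions: Et3SiCl, imidazole, DMF, 0 °C
Reagents that add atoms: chlorotriethylsilane, CC[Si](Cl)(CC)CC
Why: O-silylation of the hydroperoxide under standard silyl chloride/imidazole conditions gives the silylperoxy ketal, which can be chromatographed and ionised by a Lewis acid.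

Step 9
Reactants: 12 cinnamyl bromide [(E)-(3-bromoprop-1-en-1-yl)benzene]; 13 tert-butyl acetate
Product: 14 tert-butyl (4E)-5-phenylpent-4-enoate
Conditions: LiN(iPr)2, 13 (1.5 equiv), THF, −78 °C; then 12, −78 → −20 °C
Reagents that add atoms: none
Why: Alkylation of the lithium enolate of a tert-butyl ester (no Claisen self-condensation) with a primary allylic bromide at the unhindered terminus; the E-styrene is carried over unchanged and excess enolate limits dialkylation.

Step 10
Reactants: 14 tert-butyl (4E)-5-phenylpent-4-enoate
Product: 15 (4E)-5-phenylpent-4-en-1-ol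
Conditions: LiAlH4, THF, 0 °C
Reagents that add atoms: none
Why: Hydride reduction of the ester to the primary alcohol; the remote styrene is not reduced.

Step 11
Reactants: 15 (4E)-5-phenylpent-4-en-1-ol
Product: 16 1-phenyl-5-{[(4E)-5-phenylpent-4-en-1-yl]sulfanyl}-1H-tetrazole
Conditions: 1-phenyl-1H-tetrazole-5-thiol, PPh3, diisopropyl azodicarboxylate, THF, 0 °C → rt
Reagents that add atoms: 1-phenyl-1H-tetrazole-5-thiol, Sc1nnnn1-c1ccccc1
Why: Mitsunobu thioetherification of a primary alcohol with an acidic heteroaryl thiol.

Step 12
Reactants: 16 1-phenyl-5-{[(4E)-5-phenylpent-4-en-1-yl]sulfanyl}-1H-tetrazole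
Product: 17 1-phenyl-5-{[(4E)-5-phenylpent-4-en-1-yl]sulfonyl}-1H-tetrazole
Conditions: (NH4)6Mo7O24·4H2O (cat.), 30% aq. H2O2, EtOH, 0 °C → rt
Reagents that add atoms: hydrogen peroxide, OO
Why: Molybdate-catalysed peroxide oxidation of sulfide to sulfone; the peroxomolybdate oxidant prefers sulfur over the styrene, unlike a peracid.

Step 13
Reactants: 11 3-methoxy-3-[(triethylsilyl)peroxy]butyl benzoate; 7 tert-butyl{[(4R)-4,6-dimethylhept-6-en-1-yl]oxy}diphenylsilane
Product: 18 2-[(3R,5R)-5-[(2R)-5-{[tert-butyl(diphenyl)silyl]oxy}-2-methylpentyl]-3,5-dimethyl-1,2-dioxolan-3-yl]ethyl benzoate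
Conditions: 11 (1.5 equiv), SnCl4 (1.2 equiv), CH2Cl2, −78 °C; aq. NaHCO3; flash chromatography, then preparative HPLC
Reagents that add atoms: none
Why: SnCl4 removes the methoxy group of 11 to give the C3 peroxycarbenium ion, to which the unsubstituted CH2 terminus of the 1,1-disubstituted alkene of 7 adds (C3–C4 bond), leaving the charge on the tertiary carbon C5. The silyl-bearing peroxide oxygen then captures this cation (O1–C5 bond) and the triethylsilyl group is lost, so the 1,2-dioxolane arises by a stepwise cationic [3+2] annulation. The closest known reaction type is the SnCl4- or TiCl4-promoted annulation of ketone-derived triethylsilylperoxy ketals with 2-methyl-1-alkenes to 3,3,5,5-tetrasubstituted 1,2-dioxolanes, and a dialkyl peroxycarbenium ion paired with an unfunctionalised 2-methyl-1-alkene lies within that scope. The ring closes by intramolecular capture of a trigonal carbocation by oxygen to form a five-membered ring; no π bond is broken in the closure, so it is a cation–nucleophile recombination and not an exo or endo addition. C3 becomes stereogenic in the C–C bond formation and C5 in the ring closure, and neither has a controlling element: the peroxycarbenium ion is planar (the configuration of racemic 11 is lost), methyl and CH2 substituents differ little at both carbons, and C7 is insulated from C5 by the C6 methylene. The step does need regioselectivity, secured by the 1,1-disubstitution that allows only the tertiary cation; chemoselectivity, secured by the absence of any second nucleophilic alkene (the styryl diene is added later) and by a silyl ether and a benzoate that tolerate SnCl4 at −78 °C; and ring closure ahead of proton loss, favoured by the peroxide oxygen being placed to form a five-membered ring. All four diastereomers are therefore to be expected, and the (3R,5R) isomer 18 with trans ring methyl groups is to be separated by chromatography, with 11 used in excess because it is the cheap partner.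

Step 14
Reactants: 18 2-[(3R,5R)-5-[(2R)-5-{[tert-butyl(diphenyl)silyl]oxy}-2-methylpentyl]-3,5-dimethyl-1,2-dioxolan-3-yl]ethyl benzoate
Product: 19 2-[(3R,5R)-5-[(2R)-5-hydroxy-2-methylpentyl]-3,5-dimethyl-1,2-dioxolan-3-yl]ethyl benzoate
Conditions: Bu4NF, AcOH (1:1), THF, 0 °C → rt
Reagents that add atoms: none
Why: Fluoride-mediated desilylation, buffered with acetic acid so that the benzoate is not attacked; a peroxide without α-hydrogens is inert to fluoride.

Step 15
Reactants: 19 2-[(3R,5R)-5-[(2R)-5-hydroxy-2-methylpentyl]-3,5-dimethyl-1,2-dioxolan-3-yl]ethyl benzoate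
Product: 20 2-[(3R,5R)-3,5-dimethyl-5-[(2R)-2-methyl-5-oxopentyl]-1,2-dioxolan-3-yl]ethyl benzoate
Conditions: Dess–Martin periodinane, CH2Cl2, 0 °C → rt
Reagents that add atoms: none
Why: Dess–Martin oxidation of the primary alcohol to the aldehyde, metal-free and non-reducing, so the O–O bond is untouched; C7 is γ to the aldehyde and cannot epimerise.

Step 16
Reactants: 20 2-[(3R,5R)-3,5-dimethyl-5-[(2R)-2-methyl-5-oxopentyl]-1,2-dioxolan-3-yl]ethyl benzoate; 17 1-phenyl-5-{[(4E)-5-phenylpent-4-en-1-yl]sulfonyl}-1H-tetrazole
Product: 21 2-[(3R,5R)-3,5-dimethyl-5-[(2R,5E,9E)-2-methyl-10-phenyldeca-5,9-dien-1-yl]-1,2-dioxolan-3-yl]ethyl benzoate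
Conditions: 17 (1.3 equiv), KN(SiMe3)2 (1.25 equiv), DME, −60 °C; then 20, −60 °C → rt
Reagents that add atoms: none
Why: Julia–Kocienski olefination: the premetalated tetrazolyl sulfone adds to the aldehyde, and Smiles rearrangement with loss of SO2 and the tetrazolyl oxide gives the alkene; the potassium base in DME is the combination known to favour the E-alkene, which sets the C10=C11 geometry. The low temperature and small excess of carbanion should leave the benzoate and the hindered peroxide alone.

Step 17
Reactants: 21 2-[(3R,5R)-3,5-dimethyl-5-[(2R,5E,9E)-2-methyl-10-phenyldeca-5,9-dien-1-yl]-1,2-dioxolan-3-yl]ethyl benzoate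
Product: 22 2-[(3R,5R)-3,5-dimethyl-5-[(2R,5E,9E)-2-methyl-10-phenyldeca-5,9-dien-1-yl]-1,2-dioxolan-3-yl]ethan-1-ol
Conditions: K2CO3 (0.2 equiv), MeOH, rt
Reagents that add atoms: none
Why: Base-catalysed transesterification of the benzoate with methanol; at this stage there is no carbonyl β to the peroxide and no α-hydrogen on the ring, so carbonate is tolerated.

Step 18
Reactants: 22 2-[(3R,5R)-3,5-dimethyl-5-[(2R,5E,9E)-2-methyl-10-phenyldeca-5,9-dien-1-yl]-1,2-dioxolan-3-yl]ethan-1-ol
Product: 24 2-[(3S,5R)-3,5-dimethyl-5-[(2R,5E,9E)-2-methyl-10-phenyldeca-5,9-dien-1-yl]-1,2-dioxolan-3-yl]acetic acid (the target), via aldehyde 23 (not isolated)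
Conditions: 2,2,6,6-tetramethylpiperidin-1-oxyl (cat.), PhI(OAc)2 (2.2 equiv), MeCN/H2O (1:1), 0 °C → rt
Reagents that add atoms: water, O
Why: Oxoammonium-catalysed oxidation with PhI(OAc)2 in aqueous acetonitrile takes the primary alcohol through the aldehyde and its hydrate to the acid in one flask; the medium is near neutral and metal-free and spares alkenes and the peroxide. The aldehyde is consumed as it forms, which leaves little time for retro-oxa-Michael opening.

## Compound list

1 | (R)-citronellal, (3R)-3,7-dimethyloct-6-enal | C[C@H](CCC=C(C)C)CC=O | starting material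
2 | (4R)-4,8-dimethylnon-7-en-2-ol (C2 epimers) | C[C@H](CCC=C(C)C)CC(C)O | intermediate
3 | (4R)-6-(5,5-dimethyl-1,2,4-trioxolan-3-yl)-4-methylhexan-2-ol (ozonide, stereoisomer mixture, not isolated) | C[C@H](CCC1OOC(C)(C)O1)CC(C)O | intermediate
4 | (4R)-4-methylheptane-1,6-diol (C6 epimers) | C[C@H](CCCO)CC(C)O | intermediate
5 | (4R)-7-{[tert-butyl(diphenyl)silyl]oxy}-4-methylheptan-2-ol (C2 epimers) | C[C@H](CCCO[Si](c1ccccc1)(c1ccccc1)C(C)(C)C)CC(C)O | intermediate
6 | (4R)-7-{[tert-butyl(diphenyl)silyl]oxy}-4-methylheptan-2-one | C[C@H](CCCO[Si](c1ccccc1)(c1ccccc1)C(C)(C)C)CC(C)=O | intermediate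
7 | tert-butyl{[(4R)-4,6-dimethylhept-6-en-1-yl]oxy}diphenylsilane | C=C(C)C[C@H](C)CCCO[Si](c1ccccc1)(c1ccccc1)C(C)(C)C | intermediate
8 | 3-methylbut-3-en-1-ol | C=C(C)CCO | starting material
9 | 3-methylbut-3-en-1-yl benzoate | C=C(C)CCOC(=O)c1ccccc1 | intermediate
10 | 3-hydroperoxy-3-methoxybutyl benzoate (racemic) | COC(C)(CCOC(=O)c1ccccc1)OO | intermediate
11 | 3-methoxy-3-[(triethylsilyl)peroxy]butyl benzoate (racemic) | COC(C)(CCOC(=O)c1ccccc1)OO[Si](CC)(CC)CC | intermediate
12 | cinnamyl bromide, (E)-(3-bromoprop-1-en-1-yl)benzene | BrC/C=C/c1ccccc1 | starting material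
13 | tert-butyl acetate | CC(=O)OC(C)(C)C | starting material
14 | tert-butyl (4E)-5-phenylpent-4-enoate | CC(C)(C)OC(=O)CC/C=C/c1ccccc1 | intermediate
15 | (4E)-5-phenylpent-4-en-1-ol | OCCC/C=C/c1ccccc1 | intermediate
16 | 1-phenyl-5-{[(4E)-5-phenylpent-4-en-1-yl]sulfanyl}-1H-tetrazole | C(CC/C=C/c1ccccc1)Sc1nnnn1-c1ccccc1 | intermediate
17 | 1-phenyl-5-{[(4E)-5-phenylpent-4-en-1-yl]sulfonyl}-1H-tetrazole | O=S(=O)(CCC/C=C/c1ccccc1)c1nnnn1-c1ccccc1 | intermediate
18 | 2-[(3R,5R)-5-[(2R)-5-{[tert-butyl(diphenyl)silyl]oxy}-2-methylpentyl]-3,5-dimethyl-1,2-dioxolan-3-yl]ethyl benzoate | C[C@H](CCCO[Si](c1ccccc1)(c1ccccc1)C(C)(C)C)C[C@]1(C)C[C@@](C)(CCOC(=O)c2ccccc2)OO1 | intermediate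
19 | 2-[(3R,5R)-5-[(2R)-5-hydroxy-2-methylpentyl]-3,5-dimethyl-1,2-dioxolan-3-yl]ethyl benzoate | C[C@H](CCCO)C[C@]1(C)C[C@@](C)(CCOC(=O)c2ccccc2)OO1 | intermediate
20 | 2-[(3R,5R)-3,5-dimethyl-5-[(2R)-2-methyl-5-oxopentyl]-1,2-dioxolan-3-yl]ethyl benzoate | C[C@H](CCC=O)C[C@]1(C)C[C@@](C)(CCOC(=O)c2ccccc2)OO1 | intermediate
21 | 2-[(3R,5R)-3,5-dimethyl-5-[(2R,5E,9E)-2-methyl-10-phenyldeca-5,9-dien-1-yl]-1,2-dioxolan-3-yl]ethyl benzoate | C[C@H](CC/C=C/CC/C=C/c1ccccc1)C[C@]1(C)C[C@@](C)(CCOC(=O)c2ccccc2)OO1 | intermediate
22 | 2-[(3R,5R)-3,5-dimethyl-5-[(2R,5E,9E)-2-methyl-10-phenyldeca-5,9-dien-1-yl]-1,2-dioxolan-3-yl]ethan-1-ol | C[C@H](CC/C=C/CC/C=C/c1ccccc1)C[C@]1(C)C[C@@](C)(CCO)OO1 | intermediate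
23 | 2-[(3S,5R)-3,5-dimethyl-5-[(2R,5E,9E)-2-methyl-10-phenyldeca-5,9-dien-1-yl]-1,2-dioxolan-3-yl]acetaldehyde (not isolated) | C[C@H](CC/C=C/CC/C=C/c1ccccc1)C[C@]1(C)C[C@@](C)(CC=O)OO1 | intermediate
24 | 2-[(3S,5R)-3,5-dimethyl-5-[(2R,5E,9E)-2-methyl-10-phenyldeca-5,9-dien-1-yl]-1,2-dioxolan-3-yl]acetic acid | C[C@H](CC/C=C/CC/C=C/c1ccccc1)C[C@]1(C)C[C@@](C)(CC(=O)O)OO1 | target

## Step count and risks

Total step count: 18. Longest linear sequence: 11 steps (steps 1–5 and 13–18).

**Step 13 (key step).**
- Most likely problem: absence of facial discrimination at both new centres, so that the material is spread over four diastereomers and the separation becomes the bottleneck.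
- Second problem: diversion of the cationic intermediates, by internal capture of the C3 peroxycarbenium ion by the benzoate carbonyl, by alkyl migration to oxygen, or by proton loss from the C5 cation before ring closure.
- Fallback: reverse the roles of the two fragments so that the other pair of ring bonds (C4–C5 and O2–C3) is formed. Starting from 7, ozonolysis in CH2Cl2/MeOH without reductive work-up would give tert-butyl{[(4R)-6-hydroperoxy-6-methoxy-4-methylheptyl]oxy}diphenylsilane F1. Silylation with Et3SiCl and imidazole would give tert-butyl({(4R)-6-methoxy-4-methyl-6-[(triethylsilyl)peroxy]heptyl}oxy)diphenylsilane F2. SnCl4 would then ionise F2 at C5 in the presence of alkene 9, whose CH2 terminus attacks C5 and whose tertiary cation at C3 is closed by the peroxide oxygen. The fallback returns to the route at 18.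
- Limit of the fallback: it answers the reactivity problems, not the stereochemical spread, which is inherent in both senses. If 18 resists separation, the isomers are separated one step later as the more polar alcohols 19.

**Step 16.**
- Most likely problem: incomplete E-selectivity between two unbranched partners, and attack of the free sulfonyl carbanion on the benzoate while the valuable aldehyde is the limiting electrophile.
- Fallback: exchange the roles of the partners. Starting from 19, mesylation (MsCl, Et3N) would give 2-[(3R,5R)-5-{(2R)-5-[(methanesulfonyl)oxy]-2-methylpentyl}-3,5-dimethyl-1,2-dioxolan-3-yl]ethyl benzoate F3. Displacement with 1-phenyl-1H-tetrazole-5-thiol and K2CO3 would give 2-[(3R,5R)-3,5-dimethyl-5-{(2R)-2-methyl-5-[(1-phenyl-1H-tetrazol-5-yl)sulfanyl]pentyl}-1,2-dioxolan-3-yl]ethyl benzoate F4. Molybdate-catalysed H2O2 oxidation would give 2-[(3R,5R)-3,5-dimethyl-5-{(2R)-2-methyl-5-[(1-phenyl-1H-tetrazol-5-yl)sulfonyl]pentyl}-1,2-dioxolan-3-yl]ethyl benzoate F5. Dess–Martin oxidation of 15 would give (4E)-5-phenylpent-4-enal F6. F5 and an excess of the cheap aldehyde F6 would be combined, with KN(SiMe3)2 added last so that the carbanion is trapped as it forms. The fallback returns at 21.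

**Step 7.**
- Most likely problem: fragmentation of the primary ozonide in the unwanted direction, or decomposition of the hydroperoxy ketal during concentration.
- Fallback: build the same hydroperoxy ketal by ketal exchange without ozone. Commercial 4-hydroxybutan-2-one F7 would be benzoylated (BzCl, pyridine, 0 °C) to 3-oxobutyl benzoate F8. Ketalisation with HC(OMe)3 and MeOH under acid catalysis would give 3,3-dimethoxybutyl benzoate F9. Acid-catalysed exchange of one methoxy group with ethereal H2O2 would give the hydroperoxy ketal. The fallback returns at 10.

**Step 18.**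
- Most likely problem: ring opening by retro-oxa-Michael loss of the peroxide at the β-peroxy aldehyde stage, or attack of the oxoammonium oxidant on the styrene.
- Fallback: divide the oxidation into two separate reactions. Starting from 22, Dess–Martin oxidation would give aldehyde 23, which is isolated. A Lindgren–Pinnick chlorite oxidation (NaClO2, NaH2PO4, 2-methylbut-2-ene, tBuOH/H2O) in a mildly acidic buffer then takes it to the acid. The fallback returns at 24 and needs no compound outside the list.

## Further compounds

F1 | step 13 | tert-butyl{[(4R)-6-hydroperoxy-6-methoxy-4-methylheptyl]oxy}diphenylsilane (C6 epimers) | C[C@H](CCCO[Si](c1ccccc1)(c1ccccc1)C(C)(C)C)CC(C)(OC)OO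
F2 | step 13 | tert-butyl({(4R)-6-methoxy-4-methyl-6-[(triethylsilyl)peroxy]heptyl}oxy)diphenylsilane (C6 epimers) | C[C@H](CCCO[Si](c1ccccc1)(c1ccccc1)C(C)(C)C)CC(C)(OC)OO[Si](CC)(CC)CC
F3 | step 16 | 2-[(3R,5R)-5-{(2R)-5-[(methanesulfonyl)oxy]-2-methylpentyl}-3,5-dimethyl-1,2-dioxolan-3-yl]ethyl benzoate | C[C@H](CCCOS(C)(=O)=O)C[C@]1(C)C[C@@](C)(CCOC(=O)c2ccccc2)OO1
F4 | step 16 | 2-[(3R,5R)-3,5-dimethyl-5-{(2R)-2-methyl-5-[(1-phenyl-1H-tetrazol-5-yl)sulfanyl]pentyl}-1,2-dioxolan-3-yl]ethyl benzoate | C[C@H](CCCSc1nnnn1-c1ccccc1)C[C@]1(C)C[C@@](C)(CCOC(=O)c2ccccc2)OO1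
F5 | step 16 | 2-[(3R,5R)-3,5-dimethyl-5-{(2R)-2-methyl-5-[(1-phenyl-1H-tetrazol-5-yl)sulfonyl]pentyl}-1,2-dioxolan-3-yl]ethyl benzoate | C[C@H](CCCS(=O)(=O)c1nnnn1-c1ccccc1)C[C@]1(C)C[C@@](C)(CCOC(=O)c2ccccc2)OO1
F6 | step 16 | (4E)-5-phenylpent-4-enal | O=CCC/C=C/c1ccccc1
F7 | step 7 | 4-hydroxybutan-2-one | CC(=O)CCO
F8 | step 7 | 3-oxobutyl benzoate | CC(=O)CCOC(=O)c1ccccc1
F9 | step 7 | 3,3-dimethoxybutyl benzoate | COC(C)(OC)CCOC(=O)c1ccccc1
F0 | step 18 | none | none
A1 | alternative 1 | (3E,6R,9E,13E)-4,6-dimethyl-14-phenyltetradeca-3,9,13-trien-2-one | C[C@H](CC/C=C/CC/C=C/c1ccccc1)C/C(C)=C/C(C)=O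
A2 | alternative 1 | (5R)-3,5-dimethyl-5-[(2R,5E,9E)-2-methyl-10-phenyldeca-5,9-dien-1-yl]-1,2-dioxolan-3-ol (C3 epimers) | C[C@H](CC/C=C/CC/C=C/c1ccccc1)C[C@]1(C)CC(C)(O)OO1
A3 | alternative 1 | (5R)-3-methoxy-3,5-dimethyl-5-[(2R,5E,9E)-2-methyl-10-phenyldeca-5,9-dien-1-yl]-1,2-dioxolane (C3 epimers) | C[C@H](CC/C=C/CC/C=C/c1ccccc1)C[C@]1(C)CC(C)(OC)OO1
A4 | alternative 2 | (4R,6R,9E,13E)-4-hydroperoxy-2,4,6-trimethyl-14-phenyltetradeca-1,9,13-triene | C[C@H](CC/C=C/CC/C=C/c1ccccc1)C[C@](C)(CC(C)=C)OO
A5 | alternative 2 | methyl 2-[(3S,5R)-3,5-dimethyl-5-[(2R,5E,9E)-2-methyl-10-phenyldeca-5,9-dien-1-yl]-1,2-dioxolan-3-yl]acetate | C[C@H](CC/C=C/CC/C=C/c1ccccc1)C[C@]1(C)C[C@@](C)(CC(=O)OC)OO1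
A6 | alternative 3 | tert-butyl({(4R)-6-methoxy-4-methyl-6-[(triethylsilyl)peroxy]heptyl}oxy)diphenylsilane (C6 epimers) | C[C@H](CCCO[Si](c1ccccc1)(c1ccccc1)C(C)(C)C)CC(C)(OC)OO[Si](CC)(CC)CC
A7 | alternative 3 | methyl 3-methylbut-3-enoate | C=C(C)CC(=O)OC
A8 | alternative 3 | methyl 2-[(3S,5R)-5-[(2R)-5-{[tert-butyl(diphenyl)silyl]oxy}-2-methylpentyl]-3,5-dimethyl-1,2-dioxolan-3-yl]acetate | C[C@H](CCCO[Si](c1ccccc1)(c1ccccc1)C(C)(C)C)C[C@]1(C)C[C@@](C)(CC(=O)OC)OO1
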